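(The data stem from a simulated flask for an exercise.)

Slowness is not my worry here: in the dusk run Q reads 0% at 20.0 s, and the flask stands for 120 s, longer than that.

| flask | Q | remark | time |
|---|---|---|---|
| dusk | 1.4 mM | run made earlier |  |
| winter | 2.2 mM | run made earlier |  |
| flask | 1.0 mM |  | 2.0 min |

| run | time / s | Q / % | L / % | J / % |
|---|---|---|---|---|
| dusk | 10.0 | 1.2 | 37.6 | 40.3 |
| dusk | 20.0 | 0 | 38.9 | 51.0 |
| dusk | 30.0 | 1.1 | 36.9 | 51.6 |
| dusk | 50.0 | 1.2 | 36.8 | 50.3 |
| dusk | 80.0 | 0 | 36.3 | 51.7 |
| dusk | 90.0 | 0 | 36.5 | 50.5 |
| winter | 15.0 | 0 | 27.2 | 51.5 |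
| winter | 30.0 | 0 | 29.1 | 57.5 |
| winter | 50.0 | 0.2 | 30.1 | 58.3 |
| winter | 60.0 | 0 | 26.9 | 59.8 |
| winter | 80.0 | 1.2 | 30.1 | 57.1 |
| winter | 90.0 | 0.7 | 28.6 | 57.6 |

(readings scatter by 1 percentage point)

- in percentages every species weighs as the Q in it: one J counts as two
- the analysis behind the earlier runs scatters by 1 percentage point, standard deviation
- the reaction counts as stopped when no species that holds the Q changes by six tenths of a point or more over the second half of the time

* at 2.0 min, what has stopped the reaction, if anything has (forward and back rates have come level / all of Q has reacted / it is still moving)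
* part of the Q gone at 2.0 min
* the L standing at 2.0 min, as a percentage of the Q charged
* the J standing at 2.0 min, as a percentage of the Q charged

So I expect Q in this flask to stand within about 1 percentage point of 0%, and the question becomes one of selectivity: where did Q go? I follow one molecule of Q. I suppose it may turn into L by itself or meet a second Q, and that a meeting grows likelier the more Q stands. A bigger charge should then leave less L, and the runs read that way: L averages 37.2% in the dusk run, more than the 28.7% of the winter run.

So I take 1/L, the Q charged per L standing. Its rise per mM of charge between these runs, the crowding price s, reads 0.997 /mM. Going down the straight line from the dusk run to 1.0 mM, I reckon L at 43.6% in the flask; this is my own figure and gives no J.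

The forecast, by a different curve, says all of Q has reacted, with 100% of Q gone, L 43.8% and J 45.6%: “Q running out ended the reaction, not an equilibrium”.

The flask gives all of Q has reacted, with 100% of Q gone, L 44.2% and J 45.1%.

    Q → L (k = 0.314 /s)
    2 Q → Z (k = 378 /M/s)
    Q + Z → G (k = 66.0 /M/s)
    Z → J (k = 0.164 /s)
    Q + L → E (k = 103 /M/s)

With the time held, J has moved 5 points from that at a charge of 0.759 mM or 1.34 mM. The flask's 1/L is 2.26, where s gave 2.29. In the neighbour charged with 4.0 mM, s gives L 18.9%, and that neighbour stands at 19.0%.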